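Everything rests on cutting the C4a–C5 bond of ring A. What remains is an intact 4-pyranone (ring C, already carrying ring B and the 3-methoxy group) whose C8a bears C8. C8 carries both the chiral 1-arylethyl group and a malonyl chain C7–C6–C5 ending in a tert-butyl ester. The step exploits three features: the meta oxygens at C5 and C7 of ring A, the C4a=C8a bond shared by rings A and C, and the nucleophilic C4a of the vinylogous ester O1–C8a=C4a–C4=O. Heating expels tert-butanol; the acylketene, as its C7 enol, closes onto C4a and aromatises, delivering the 5,7-diol with the side chain locked at C8.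

Key step: step 7

Assumption: Rh/BINAP is taken to follow its usual sense of induction with E-crotonates ((S)-BINAP gives (R)-3-arylbutanoates), so (R)-BINAP is specified; configuration and enantiomeric purity of the arylation product would be checked at that stage, the antipodal ligand or chromatography on a chiral phase being the remedy.

Remarks on the design
- Flavone numbering (O1, C2, C3, C4, C4a, C5 to C8, C8a) is used for the corresponding atoms of every intermediate. Ring B is the 4-methoxyphenyl group and ring D is the aryl group of the side chain.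
- The arrangement in space at the benzylic carbon never changes. Its descriptor is S while the future C8 is sp3 and becomes R once C8 belongs to the oxygenated π system, because the CIP ranking of C8 and ring D is then reversed.
- The malonyl chain is attached with reversed polarity. An electrophilic malonyl half-ester has a CH2 group far more acidic than the C8–H bonds and would only protonate the C8 carbanion. C8 is therefore carboxylated first, and the acid is extended with the magnesium salt of the malonic half-ester under nearly neutral conditions.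
- The precursor keeps the tert-butyl ester, which releases the ketene at the lowest temperature among simple alkyl esters and needs no reagent.
- The precursor also keeps the benzyl ether on ring D. A free phenol would trap the ketene and would make the C8–benzylic bond prone to ionisation.

Step 1
Reactants: 1 methyl (E)-but-2-enoate (methyl crotonate); 2 4-(benzyloxy)phenylboronic acid
Product: 3 methyl (3S)-3-[4-(benzyloxy)phenyl]butanoate
Conditions: Rh(acac)(C2H4)2 (3 mol %), (R)-BINAP (4.5 mol %), 2 (1.5 equiv), 1,4-dioxane/H2O 10:1, 100 °C
Reagents that add atoms: none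
Why: Hayashi–Miyaura asymmetric 1,4-addition, in which ArRh[(R)-BINAP] inserts the E-enoate through one enantiotopic face and water protonates the resulting rhodium oxa-π-allyl intermediate, which sets the benzylic centre as S while ester and benzyl ether are inert.

Step 2
Reactants: 4 2-methoxy-1-(4-methoxyphenyl)ethanone
Product: 6 2-methoxy-1-(4-methoxyphenyl)butane-1,3-dione (racemic keto–enol mixture), via lithium enolate 5 (not isolated)
Conditions: 4 (2.0 equiv), LiN(SiMe3)2 (2.1 equiv), toluene/THF, 0 °C; AcCl (1.0 equiv), 0 °C; 1 M HCl
Reagents that add atoms: acetyl chloride, CC(=O)Cl; LiN(SiMe3)2, [Li]N([Si](C)(C)C)[Si](C)(C)C (lithium of intermediate 5 only)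
Why: Claisen-type C-acylation of a lithium enolate with an acid chloride in a weakly coordinating medium, where the tight methoxy-chelated enolate reacts through carbon and the second equivalent of enolate takes up the acidic proton of the 1,3-diketone; the new centre is configurationally labile and irrelevant.

Step 3
Reactants: 6 2-methoxy-1-(4-methoxyphenyl)butane-1,3-dione; 3 methyl (3S)-3-[4-(benzyloxy)phenyl]butanoate
Product: 8 (7S)-7-[4-(benzyloxy)phenyl]-2-methoxy-1-(4-methoxyphenyl)octane-1,3,5-trione (tautomer mixture), via dilithium dienediolate 7 (not isolated)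
Conditions: 6 (2.2 equiv), LiN(i-Pr)2 (commercial solution, 4.5 equiv), THF, −78 to 0 °C; 3 (1.0 equiv), 0 °C to rt; 1 M HCl
Reagents that add atoms: LiN(i-Pr)2, [Li]N(C(C)C)C(C)C (lithium of intermediate 7 only)
Why: Acylation of a 1,3-diketone dianion at its more basic terminal carbon by an ester (Hauser-type Claisen condensation), run with excess dianion so that the more acidic triketone does not stall the reaction; the benzylic centre lies β to the ester carbonyl and cannot epimerise.

Step 4
Reactants: 8 (7S)-7-[4-(benzyloxy)phenyl]-2-methoxy-1-(4-methoxyphenyl)octane-1,3,5-trione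
Product: 9 2-{(2S)-2-[4-(benzyloxy)phenyl]propyl}-5-methoxy-6-(4-methoxyphenyl)-4H-pyran-4-one
Conditions: p-TsOH·H2O (0.2 equiv), toluene, reflux, Dean–Stark
Reagents that add atoms: none
Why: Acid-catalysed cyclodehydration of a 1,3,5-triketone, in which the enol oxygen of the aroyl terminus adds to the remote ketone and water is lost, the only six-membered oxygen heterocycle open to this chain, under conditions that leave the aryl benzyl ether intact.

Step 5
Reactants: 9 2-{(2S)-2-[4-(benzyloxy)phenyl]propyl}-5-methoxy-6-(4-methoxyphenyl)-4H-pyran-4-one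
Product: 11 (3S)-3-[4-(benzyloxy)phenyl]-2-[5-methoxy-6-(4-methoxyphenyl)-4-oxo-4H-pyran-2-yl]butanoic acid (epimers at C2), via lithium dienolate 10 (not isolated)
Conditions: LiN(SiMe3)2 (1.2 equiv), THF, −78 °C; dry CO2 gas, −78 to −20 °C; cold 1 M HCl to pH 3; concentrated below 25 °C and used at once
Reagents that add atoms: carbon dioxide, O=C=O; LiN(SiMe3)2, [Li]N([Si](C)(C)C)[Si](C)(C)C (lithium of intermediate 10 only)
Why: Lateral (vinylogous) deprotonation of a 2-alkyl-4-pyranone followed by carboxylation, in which the CH2 group on C8a is the most acidic site, its dienolate takes up small electrophiles at the exocyclic carbon so that the pyranone is restored, and the carboxylate formed cannot quench unreacted dienolate; the new C8 centre is of no consequence because it becomes planar in step 7.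

Step 6
Reactants: 11 (3S)-3-[4-(benzyloxy)phenyl]-2-[5-methoxy-6-(4-methoxyphenyl)-4-oxo-4H-pyran-2-yl]butanoic acid; 12 mono-tert-butyl malonate
Product: 15 tert-butyl (5S)-5-[4-(benzyloxy)phenyl]-4-[5-methoxy-6-(4-methoxyphenyl)-4-oxo-4H-pyran-2-yl]-3-oxohexanoate (epimers at C4), via magnesium bis(tert-butyl malonate) 13 (not isolated), via acyl imidazolide 14 (not isolated)
Conditions: 12 (2.4 equiv), Mg(OEt)2 (1.2 equiv), THF, rt, then evaporation; 11, 1,1'-carbonyldiimidazole (1.1 equiv), THF, 0 °C to rt; both combined, rt to 35 °C; cold 0.5 M HCl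
Reagents that add atoms: 1,1'-carbonyldiimidazole, O=C(n1ccnc1)n1ccnc1 (imidazolyl group of intermediate 14 only); Mg(OEt)2, CC[O-].CC[O-].[Mg+2] (magnesium of intermediate 13 only)
Why: Masamune–Brooks homologation (decarboxylative Claisen condensation of a magnesium malonate half-ester with an acyl imidazolide), chosen because its nearly neutral, chelation-driven conditions tolerate the very acidic C8–H and the tert-butyl ester and leave the benzylic centre untouched.

Step 7
Reactants: 15 tert-butyl (5S)-5-[4-(benzyloxy)phenyl]-4-[5-methoxy-6-(4-methoxyphenyl)-4-oxo-4H-pyran-2-yl]-3-oxohexanoate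
Product: 19 8-{(1R)-1-[4-(benzyloxy)phenyl]ethyl}-5,7-dihydroxy-3-methoxy-2-(4-methoxyphenyl)-4H-chromen-4-one, via acylketene 16 (not isolated), via dienylketene 17 (not isolated), via cyclohexadienone 18 (not isolated)
Conditions: xylenes, 140 °C, slow addition of 15 by syringe pump (final 2 mM), argon sweep to carry off t-BuOH
Reagents that add atoms: none
Why: Proposed new method: the chelated enol of β-keto ester 15 loses t-BuOH through a six-membered transition state to give acylketene 16, and tautomerisation of the C7 ketone toward the doubly activated C8–H gives the (E)-enol 17, a dienylketene in which C5=C6, C7=C8 and C8a=C4a form a cisoid triene. Thermal disrotatory six-electron electrocyclisation, polarised by the C7 hydroxyl donor and the electrophilic ketene carbon so that it can equally be read as attack of C4a on C5, forms the C4a–C5 bond and closes ring A as an all-carbon six-membered ring (dienone 18), which aromatises irreversibly by moving the C4a proton to O5. The closest known reaction types are acylketene release from tert-butyl acetoacetates, the dienylketene closure that ends the Danheiser and Moore benzannulations and the acid-promoted cyclisation of 4-aryl-3-oxobutanoates to naphthalene-1,3-diols, none of which has used the C=C bond of a 4-pyranone as the terminus. No stereocentre is created, since C8 and C4a end up planar, and the benzylic centre keeps its configuration because none of its bonds is broken in the productive geometry. Site selectivity is built into the substrate, as C4a is the only atom that gives a six-membered ring and O1 cannot accept the acyl carbon, and it fixes the side chain at C8 without any 6/8 ambiguity. Chemoselectivity against ketene dimerisation, re-addition of t-BuOH and capture by product phenols rests on high dilution, removal of t-BuOH and the thermal reversibility of those additions, while the benzyl ether keeps ring D from trapping the ketene.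

Step 8
Reactants: 19 8-{(1R)-1-[4-(benzyloxy)phenyl]ethyl}-5,7-dihydroxy-3-methoxy-2-(4-methoxyphenyl)-4H-chromen-4-one
Product: 20 5,7-dihydroxy-8-[(1R)-1-(4-hydroxyphenyl)ethyl]-3-methoxy-2-(4-methoxyphenyl)-4H-chromen-4-one
Conditions: H2 (1 atm), Pd/C (10 wt % Pd), EtOAc/MeOH, rt
Reagents that add atoms: none
Why: Catalytic hydrogenolysis of an aryl benzyl ether under neutral conditions, which leaves the tetrasubstituted C2=C3 bond, the C4 carbonyl group, both methyl ethers and the diarylmethine C–C bonds alone and avoids the acids that could ionise the C8–benzylic bond once ring D is a free phenol.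

Compound list
1 | methyl (E)-but-2-enoate | C/C=C/C(=O)OC | starting material
2 | 4-(benzyloxy)phenylboronic acid | OB(O)c1ccc(OCc2ccccc2)cc1 | starting material
3 | methyl (3S)-3-[4-(benzyloxy)phenyl]butanoate | COC(=O)C[C@H](C)c1ccc(OCc2ccccc2)cc1 | intermediate
4 | 2-methoxy-1-(4-methoxyphenyl)ethanone | COCC(=O)c1ccc(OC)cc1 | starting material
5 | lithium enolate of 4 (not isolated) | COC=C(O[Li])c1ccc(OC)cc1 | intermediate
6 | 2-methoxy-1-(4-methoxyphenyl)butane-1,3-dione | COc1ccc(C(=O)C(OC)C(C)=O)cc1 | intermediate
7 | dilithium dienediolate (dianion) of 6 (not isolated) | C=C(O[Li])C(OC)=C(O[Li])c1ccc(OC)cc1 | intermediate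
8 | (7S)-7-[4-(benzyloxy)phenyl]-2-methoxy-1-(4-methoxyphenyl)octane-1,3,5-trione | COc1ccc(C(=O)C(OC)C(=O)CC(=O)C[C@H](C)c2ccc(OCc3ccccc3)cc2)cc1 | intermediate
9 | 2-{(2S)-2-[4-(benzyloxy)phenyl]propyl}-5-methoxy-6-(4-methoxyphenyl)-4H-pyran-4-one | COc1ccc(-c2oc(C[C@H](C)c3ccc(OCc4ccccc4)cc3)cc(=O)c2OC)cc1 | intermediate
10 | lithium 2-alkylidene-2H-pyran-4-olate (lateral dienolate of 9, not isolated) | COc1ccc(C2=C(OC)C(O[Li])=CC(=C[C@H](C)c3ccc(OCc4ccccc4)cc3)O2)cc1 | intermediate
11 | (3S)-3-[4-(benzyloxy)phenyl]-2-[5-methoxy-6-(4-methoxyphenyl)-4-oxo-4H-pyran-2-yl]butanoic acid, epimers at C2 | COc1ccc(-c2oc(C(C(=O)O)[C@H](C)c3ccc(OCc4ccccc4)cc3)cc(=O)c2OC)cc1 | intermediate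
12 | mono-tert-butyl malonate | CC(C)(C)OC(=O)CC(=O)O | starting material
13 | magnesium bis(3-tert-butoxy-3-oxopropanoate) (not isolated) | CC(C)(C)OC(=O)CC(=O)[O-].CC(C)(C)OC(=O)CC(=O)[O-].[Mg+2] | intermediate
14 | acyl imidazolide of 11 (not isolated) | COc1ccc(-c2oc(C(C(=O)n3ccnc3)[C@H](C)c3ccc(OCc4ccccc4)cc3)cc(=O)c2OC)cc1 | intermediate
15 | tert-butyl (5S)-5-[4-(benzyloxy)phenyl]-4-[5-methoxy-6-(4-methoxyphenyl)-4-oxo-4H-pyran-2-yl]-3-oxohexanoate, epimers at C4 | CC(C)(C)OC(=O)CC(=O)C(c1cc(=O)c(OC)c(-c2ccc(OC)cc2)o1)[C@H](C)c1ccc(OCc2ccccc2)cc1 | intermediate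
16 | acylketene formed from 15 by loss of tert-butanol (not isolated) | O=C=CC(=O)C(c1cc(=O)c(OC)c(-c2ccc(OC)cc2)o1)[C@H](C)c1ccc(OCc2ccccc2)cc1 | intermediate
17 | (E)-C7-enol of 16, hydroxydienylketene with C6 cis to C8a (not isolated) | O=C=C/C(O)=C(\c1cc(=O)c(OC)c(-c2ccc(OC)cc2)o1)[C@H](C)c1ccc(OCc2ccccc2)cc1 | intermediate
18 | 4aH-chromene-4,5-dione (cyclohexadienone tautomer of 19, C4a unassigned, not isolated) | COc1ccc(C2=C(OC)C(=O)C3C(=O)C=C(O)C([C@H](C)c4ccc(OCc5ccccc5)cc4)=C3O2)cc1 | intermediate
19 | 8-{(1R)-1-[4-(benzyloxy)phenyl]ethyl}-5,7-dihydroxy-3-methoxy-2-(4-methoxyphenyl)-4H-chromen-4-one | COc1ccc(-c2oc3c([C@H](C)c4ccc(OCc5ccccc5)cc4)c(O)cc(O)c3c(=O)c2OC)cc1 | intermediate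
20 | 5,7-dihydroxy-8-[(1R)-1-(4-hydroxyphenyl)ethyl]-3-methoxy-2-(4-methoxyphenyl)-4H-chromen-4-one | COc1ccc(-c2oc3c([C@H](C)c4ccc(O)cc4)c(O)cc(O)c3c(=O)c2OC)cc1 | target

Total step count: 8. Longest linear sequence: 7 (steps 1, 3, 4, 5, 6, 7, 8; the branch through step 2 is equally long).

Steps most likely to fail

**Step 7.**
- Several processes could outrun the closure:
  - dimerisation of the acylketene;
  - capture of adventitious water followed by decarboxylation;
  - a 1,5-hydrogen shift from the benzylic C–H to the ketene carbon in the unproductive enol geometry, which would also erase the stereocentre.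
- The partly aromatic C=C bond of the pyranone may also be too reluctant a triene terminus.
- The fallback keeps the pyranone-first logic, and with it the C8 regiochemistry. It builds ring A by known ionic reactions, making C4a–C5 by carbonylation and closing the ring at C5–C6.
- It sets out from pyranone 9. Electrophilic α-bromination of the vinylogous ester (NBS, CH2Cl2, 0 °C, dark) should give the 3-bromopyranone F1.
- Palladium-catalysed methoxycarbonylation (Pd(OAc)2, dppf, CO 1 atm, MeOH, Et3N, DMF, 70 °C) should give the methyl 4-pyranone-3-carboxylate F2.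
- Lateral deprotonation (LiN(SiMe3)2, 2.2 equiv, THF, −78 °C) and acetylation with N-methoxy-N-methylacetamide should give the methyl ketone F3.
- A Dieckmann-type condensation of the acetyl methyl group onto the ring ester (KOt-Bu, THF, 0 °C to rt, then dilute HCl) comes back to the route at 19. This is the reaction type that turns 2-acetonylbenzoates into naphthalene-1,3-diols.

**Step 6.**
- The imidazolide is hindered and very easily enolised. Proton transfer to the magnesium enolate, and loss of CO2 from acid that is not yet activated, may therefore outpace C-acylation.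
- The fallback replaces the basic magnesium enolate by a far more acidic, non-basic carbon nucleophile (Oikawa–Yonemitsu method).
- Setting out from acid 11, carbodiimide coupling with Meldrum's acid (EDC·HCl, DMAP, CH2Cl2, 0 °C) should give the acyl Meldrum's acid F4.
- Alcoholysis of F4 with excess t-BuOH (toluene, 80 °C) comes back to the route at 15. Any material that closes directly to 19 at this stage is not lost.

**Step 3.**
- Proton transfer from the enolisable ester to the strongly basic dianion, together with slow collapse of the tetrahedral intermediate, may hold conversion down.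
- The fallback exchanges acylation for aldol addition and oxidation.
- Setting out from ester 3, i-Bu2AlH (CH2Cl2, −78 °C) should give (3S)-3-[4-(benzyloxy)phenyl]butanal F5.
- Addition of F5 to dianion 7 at −78 °C, where carbonyl addition outruns proton transfer, should give the β-hydroxy diketone F6 as a mixture of diastereomers.
- Oxidation with IBX (EtOAc, 75 °C) comes back to the route at triketone 8.

Further compounds
F1 | step 7 | 2-{(2S)-2-[4-(benzyloxy)phenyl]propyl}-3-bromo-5-methoxy-6-(4-methoxyphenyl)-4H-pyran-4-one | COc1ccc(-c2oc(C[C@H](C)c3ccc(OCc4ccccc4)cc3)c(Br)c(=O)c2OC)cc1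
F2 | step 7 | methyl 2-{(2S)-2-[4-(benzyloxy)phenyl]propyl}-5-methoxy-6-(4-methoxyphenyl)-4-oxo-4H-pyran-3-carboxylate | COC(=O)c1c(C[C@H](C)c2ccc(OCc3ccccc3)cc2)oc(-c2ccc(OC)cc2)c(OC)c1=O
F3 | step 7 | methyl 2-{(4S)-4-[4-(benzyloxy)phenyl]-2-oxopentan-3-yl}-5-methoxy-6-(4-methoxyphenyl)-4-oxo-4H-pyran-3-carboxylate, epimers at C3 of the side chain | COC(=O)c1c(C(C(C)=O)[C@H](C)c2ccc(OCc3ccccc3)cc2)oc(-c2ccc(OC)cc2)c(OC)c1=O
F4 | step 6 | 5-{(3S)-3-[4-(benzyloxy)phenyl]-2-[5-methoxy-6-(4-methoxyphenyl)-4-oxo-4H-pyran-2-yl]butanoyl}-2,2-dimethyl-1,3-dioxane-4,6-dione | COc1ccc(-c2oc(C(C(=O)C3C(=O)OC(C)(C)OC3=O)[C@H](C)c3ccc(OCc4ccccc4)cc3)cc(=O)c2OC)cc1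
F5 | step 3 | (3S)-3-[4-(benzyloxy)phenyl]butanal | O=CC[C@H](C)c1ccc(OCc2ccccc2)cc1
F6 | step 3 | (7S)-7-[4-(benzyloxy)phenyl]-5-hydroxy-2-methoxy-1-(4-methoxyphenyl)octane-1,3-dione | COc1ccc(C(=O)C(OC)C(=O)CC(O)C[C@H](C)c2ccc(OCc3ccccc3)cc2)cc1
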